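## Retrosynthetic overview

1. C3′–OOH: last-step Schenck ene reaction (singlet oxygen) on a prenyl side chain; the C4 acetate comes from a 1,3-anti diol made by hydroxyl-directed reduction of a β-hydroxy enone.
2. Ten-membered ring (formed second): Nozaki–Hiyama–Kishi closure of the C4–C5 bond, E-alkenyl iodide onto a β-hydroxy aldehyde.
3. C2 tertiary carbinol: Sharpless epoxidation and hydride opening of the allylic alcohol obtained by Horner–Wadsworth–Emmons homologation of a cyclopropyl methyl ketone.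
4. Three-membered ring (formed first): hydroxyl-directed Simmons–Smith reaction on an E-allylic alcohol whose carbinol centre comes from (S)-lactate.
5. C9 quaternary centre: phosphine-directed, copper-mediated syn-SN2′ substitution (1,3-chirality transfer) of an allylic ester built from (S)-lactaldehyde and an alkenyllithium derived from 6-methylhept-5-en-2-one.

Locants follow the bicyclo[8.1.0]undecane numbering of the target: C1/C10 cyclopropane CH, C11 cyclopropane CH2, C2 tertiary carbinol, C4 acetoxy carbon, C5=C6 ring alkene, C9 quaternary carbon, C1′–C5′ side chain.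

Assumption: C3′ is remote from every other stereocentre, so the last step is not expected to be selective there; the (3′S) hydroperoxide is separated from its C3′ epimer by HPLC (a stereocontrolled alternative is given with the fallbacks).

Assumption: the O-silylated lactate ester is bought (otherwise it is one step from ethyl (S)-lactate).

## Route

Step 1
Reactants: 1 ethyl (2S)-2-[(tert-butyldimethylsilyl)oxy]propanoate
Product: 2 (2S)-2-[(tert-butyldimethylsilyl)oxy]propanal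
Conditions: i-Bu2AlH (1.1 equiv), CH2Cl2, −78 °C
Reagents that add atoms: none
Why: Partial ester reduction stops at the aluminium hemiacetal at −78 °C and releases the aldehyde on work-up without touching the lactate stereocentre.

Step 2
Reactants: 3 6-methylhept-5-en-2-one
Product: 5 6-methylhept-5-en-1-yne, via enol phosphate 4 (not isolated)
Conditions: LiN(i-Pr)2 (1.05 equiv), THF, −78 °C; ClP(O)(OEt)2; then LiN(i-Pr)2 (2.3 equiv), −78 °C to rt
Reagents that add atoms: none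
Why: Kinetic enolisation at the methyl group, O-phosphorylation and base-induced elimination convert the methyl ketone into the terminal alkyne (Negishi alkyne synthesis).

Step 3
Reactants: 5 6-methylhept-5-en-1-yne
Product: 7 (1E)-1-iodo-2,6-dimethylhepta-1,5-diene, via alkenylalane 6 (not isolated)
Conditions: AlMe3 (2 equiv), Cp2ZrCl2 (0.25 equiv), CH2Cl2, 0 °C to rt; then I2, THF, −30 °C
Reagents that add atoms: trimethylaluminium C[Al](C)C; iodine II
Why: Negishi zirconium-catalysed carboalumination adds Me and Al syn across the alkyne with Me on the internal carbon, and iodinolysis with retention gives the E alkenyl iodide.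

Step 4
Reactants: 7 (1E)-1-iodo-2,6-dimethylhepta-1,5-diene; 2 (2S)-2-[(tert-butyldimethylsilyl)oxy]propanal
Product: 9 (2S,3R,4E)-2-[(tert-butyldimethylsilyl)oxy]-5,9-dimethyldeca-4,8-dien-3-ol, via alkenyllithium 8 (not isolated)
Conditions: 7, t-BuLi (2.1 equiv), Et2O, −78 °C; then 2, −78 °C
Reagents that add atoms: none
Why: Iodine–lithium exchange with retention, then Felkin–Anh addition to the non-chelating α-silyloxy aldehyde, sets the (3R) carbinol anti to the (2S) silyloxy group (about 5:1 expected, minor isomer removed by chromatography).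

Step 5
Reactants: 9 (2S,3R,4E)-2-[(tert-butyldimethylsilyl)oxy]-5,9-dimethyldeca-4,8-dien-3-ol
Product: 10 (2S,3R,4E)-2-[(tert-butyldimethylsilyl)oxy]-5,9-dimethyldeca-4,8-dien-3-yl 2-(diphenylphosphanyl)benzoate
Conditions: 2-(diphenylphosphanyl)benzoic acid, DCC, 4-(dimethylamino)pyridine (cat.), CH2Cl2, rt
Reagents that add atoms: 2-(diphenylphosphanyl)benzoic acid OC(=O)c1ccccc1P(c1ccccc1)c1ccccc1
Why: Steglich esterification installs the phosphine-bearing directing leaving group without change at either stereocentre.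

Step 6
Reactants: 10 (2S,3R,4E)-2-[(tert-butyldimethylsilyl)oxy]-5,9-dimethyldeca-4,8-dien-3-yl 2-(diphenylphosphanyl)benzoate; 11 (4-bromobut-1-yn-1-yl)trimethylsilane
Product: 13 tert-butyldimethyl{[(2S,3E,5S)-5-methyl-5-(4-methylpent-3-en-1-yl)-9-(trimethylsilyl)non-3-en-8-yn-2-yl]oxy}silane, via Grignard reagent 12 (not isolated)
Conditions: 11, Mg, Et2O, rt; then 10, CuBr·SMe2 (0.5 equiv), Et2O, rt
Reagents that add atoms: none
Why: Phosphine-directed copper-mediated syn-SN2′ allylic substitution (Breit) delivers the alkyl group to the alkene terminus on the face of the leaving group, so the (3R) carbinol configuration is transferred to the new quaternary centre (future C9) and the E-disubstituted alkene is formed.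

Step 7
Reactants: 13 tert-butyldimethyl{[(2S,3E,5S)-5-methyl-5-(4-methylpent-3-en-1-yl)-9-(trimethylsilyl)non-3-en-8-yn-2-yl]oxy}silane
Product: 14 (2S,3E,5S)-5-methyl-5-(4-methylpent-3-en-1-yl)non-3-en-8-yn-2-ol
Conditions: Bu4NF (3 equiv), THF, 0 °C to rt
Reagents that add atoms: none
Why: Fluoride-mediated desilylation cleaves the O–Si and the alkynyl C–Si bond in one operation.

Step 8
Reactants: 14 (2S,3E,5S)-5-methyl-5-(4-methylpent-3-en-1-yl)non-3-en-8-yn-2-ol
Product: 16 (2S,3E,5S,8E)-9-iodo-5,8-dimethyl-5-(4-methylpent-3-en-1-yl)nona-3,8-dien-2-ol, via alkenylalane alkoxide 15 (not isolated)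
Conditions: AlMe3 (3.5 equiv), Cp2ZrCl2 (0.3 equiv), CH2Cl2, 0 °C to rt; then I2, THF, −30 °C
Reagents that add atoms: trimethylaluminium C[Al](C)C; iodine II
Why: Negishi carboalumination and iodinolysis of the terminal alkyne (alcohol carried as its aluminium alkoxide, internal alkenes inert) give the E trisubstituted alkenyl iodide needed for ring closure.

Step 9
Reactants: 16 (2S,3E,5S,8E)-9-iodo-5,8-dimethyl-5-(4-methylpent-3-en-1-yl)nona-3,8-dien-2-ol
Product: 17 (1S)-1-{(1S,2S)-2-[(1E,5S)-1-iodo-2,5,9-trimethyldeca-1,8-dien-5-yl]cyclopropyl}ethan-1-ol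
Conditions: Et2Zn (3 equiv), CH2I2 (3 equiv), CH2Cl2, −10 to 0 °C
Reagents that add atoms: diiodomethane ICI
Why: Hydroxyl-directed Simmons–Smith cyclopropanation (Furukawa reagent): the zinc alkoxide of the (S) carbinol delivers CH2 to the alkene face it occupies in the conformer with the carbinol C–H eclipsing the alkene, which sets C1 and C10 as (S,S) (trans because the alkene is E), while the undirected prenyl alkene and the alkenyl iodide react far more slowly.

Step 10
Reactants: 17 (1S)-1-{(1S,2S)-2-[(1E,5S)-1-iodo-2,5,9-trimethyldeca-1,8-dien-5-yl]cyclopropyl}ethan-1-ol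
Product: 18 1-{(1S,2S)-2-[(1E,5S)-1-iodo-2,5,9-trimethyldeca-1,8-dien-5-yl]cyclopropyl}ethan-1-one
Conditions: Dess–Martin periodinane, pyridine, CH2Cl2, rt
Reagents that add atoms: none
Why: Dess–Martin oxidation removes the relay carbinol centre and gives the methyl ketone that carries C2 and its methyl group; the cyclopropyl α-CH does not epimerise.

Step 11
Reactants: 18 1-{(1S,2S)-2-[(1E,5S)-1-iodo-2,5,9-trimethyldeca-1,8-dien-5-yl]cyclopropyl}ethan-1-one; 19 triethyl phosphonoacetate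
Product: 21 ethyl (2E)-3-{(1S,2S)-2-[(1E,5S)-1-iodo-2,5,9-trimethyldeca-1,8-dien-5-yl]cyclopropyl}but-2-enoate, via sodium phosphonate 20 (not isolated)
Conditions: 19, NaH, THF, 0 °C; then 18, 65 °C
Reagents that add atoms: none
Why: Horner–Wadsworth–Emmons olefination of the methyl ketone places the ester trans to the larger cyclopropyl group (E major, minor Z isomer removed by chromatography).

Step 12
Reactants: 21 ethyl (2E)-3-{(1S,2S)-2-[(1E,5S)-1-iodo-2,5,9-trimethyldeca-1,8-dien-5-yl]cyclopropyl}but-2-enoate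
Product: 22 (2E)-3-{(1S,2S)-2-[(1E,5S)-1-iodo-2,5,9-trimethyldeca-1,8-dien-5-yl]cyclopropyl}but-2-en-1-ol
Conditions: i-Bu2AlH (2.5 equiv), CH2Cl2, −78 °C
Reagents that add atoms: none
Why: 1,2-Reduction of the enoate by the aluminium hydride gives the allylic alcohol and leaves the alkenyl iodide intact at low temperature.

Step 13
Reactants: 22 (2E)-3-{(1S,2S)-2-[(1E,5S)-1-iodo-2,5,9-trimethyldeca-1,8-dien-5-yl]cyclopropyl}but-2-en-1-ol
Product: 23 [(2R,3R)-3-{(1S,2S)-2-[(1E,5S)-1-iodo-2,5,9-trimethyldeca-1,8-dien-5-yl]cyclopropyl}-3-methyloxiran-2-yl]methanol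
Conditions: Ti(Oi-Pr)4 (10 mol %), diethyl D-(−)-tartrate (12 mol %), t-BuOOH, 4 Å molecular sieves, CH2Cl2, −20 °C
Reagents that add atoms: tert-butyl hydroperoxide CC(C)(C)OO
Why: Katsuki–Sharpless asymmetric epoxidation touches only the allylic alcohol alkene and the D-(−)-tartrate catalyst fixes the face (reagent control), creating the tertiary C–O stereocentre that becomes C2.

Step 14
Reactants: 23 [(2R,3R)-3-{(1S,2S)-2-[(1E,5S)-1-iodo-2,5,9-trimethyldeca-1,8-dien-5-yl]cyclopropyl}-3-methyloxiran-2-yl]methanol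
Product: 24 (3S)-3-{(1S,2S)-2-[(1E,5S)-1-iodo-2,5,9-trimethyldeca-1,8-dien-5-yl]cyclopropyl}butane-1,3-diol
Conditions: NaAlH2(OCH2CH2OMe)2, THF, 0 °C
Reagents that add atoms: none
Why: Directed hydride opening of the 2,3-epoxy alcohol: the alkoxyaluminate delivers hydride intramolecularly to the secondary epoxide carbon (SN2), so the tertiary C–O bond is untouched and the carbinol is obtained as (S).

Step 15
Reactants: 24 (3S)-3-{(1S,2S)-2-[(1E,5S)-1-iodo-2,5,9-trimethyldeca-1,8-dien-5-yl]cyclopropyl}butane-1,3-diol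
Product: 25 (3S)-3-hydroxy-3-{(1S,2S)-2-[(1E,5S)-1-iodo-2,5,9-trimethyldeca-1,8-dien-5-yl]cyclopropyl}butanal
Conditions: 2,2,6,6-tetramethylpiperidin-1-oxyl (10 mol %), PhI(OAc)2, CH2Cl2, 0 °C to rt
Reagents that add atoms: none
Why: Oxoammonium-mediated oxidation converts only the primary alcohol, since the tertiary carbinol cannot be oxidised; the aldehyde is used at once.

Step 16
Reactants: 25 (3S)-3-hydroxy-3-{(1S,2S)-2-[(1E,5S)-1-iodo-2,5,9-trimethyldeca-1,8-dien-5-yl]cyclopropyl}butanal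
Product: 27 (1S,2S,4RS,5E,9S,10S)-2,6,9-trimethyl-9-(4-methylpent-3-en-1-yl)bicyclo[8.1.0]undec-5-ene-2,4-diol, via alkenylchromium dichloride 26 (not isolated)
Conditions: CrCl2 (10 equiv), NiCl2 (2 mol %), DMSO/THF, rt, 0.003 M, slow addition
Reagents that add atoms: none
Why: Nozaki–Hiyama–Kishi reaction: oxidative addition of the alkenyl iodide to zerovalent nickel, transmetalation to trivalent chromium and addition to the aldehyde close the ten-membered ring with retention of the E alkene and tolerance of the free tertiary hydroxyl; both C4 epimers are carried on because C4 is oxidised next.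

Step 17
Reactants: 27 (1S,2S,4RS,5E,9S,10S)-2,6,9-trimethyl-9-(4-methylpent-3-en-1-yl)bicyclo[8.1.0]undec-5-ene-2,4-diol
Product: 28 (1S,2S,5E,9S,10S)-2-hydroxy-2,6,9-trimethyl-9-(4-methylpent-3-en-1-yl)bicyclo[8.1.0]undec-5-en-4-one
Conditions: Dess–Martin periodinane, pyridine, CH2Cl2, 0 °C
Reagents that add atoms: none
Why: Dess–Martin oxidation of the secondary allylic alcohol converges both C4 epimers on one β-hydroxy enone under non-basic conditions that avoid retro-aldol cleavage.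

Step 18
Reactants: 28 (1S,2S,5E,9S,10S)-2-hydroxy-2,6,9-trimethyl-9-(4-methylpent-3-en-1-yl)bicyclo[8.1.0]undec-5-en-4-one
Product: 29 (1S,2S,4S,5E,9S,10S)-2,6,9-trimethyl-9-(4-methylpent-3-en-1-yl)bicyclo[8.1.0]undec-5-ene-2,4-diol
Conditions: Me4NBH(OAc)3, MeCN/AcOH (1:1), −30 °C
Reagents that add atoms: none
Why: Evans–Saksena hydroxyl-directed reduction: the C2 alkoxide binds boron and delivers hydride intramolecularly through a chair transition state with both ring bonds equatorial, giving the 1,3-anti diol, that is (4S).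

Step 19
Reactants: 29 (1S,2S,4S,5E,9S,10S)-2,6,9-trimethyl-9-(4-methylpent-3-en-1-yl)bicyclo[8.1.0]undec-5-ene-2,4-diol
Product: 30 (1S,2S,4S,5E,9S,10S)-2-hydroxy-2,6,9-trimethyl-9-(4-methylpent-3-en-1-yl)bicyclo[8.1.0]undec-5-en-4-yl acetate
Conditions: Ac2O (1.5 equiv), pyridine, 4-(dimethylamino)pyridine (cat.), CH2Cl2, 0 °C
Reagents that add atoms: acetic anhydride CC(=O)OC(C)=O
Why: Nucleophile-catalysed acylation acetylates the secondary allylic hydroxyl selectively because the tertiary cyclopropyl carbinol is too hindered to react.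

Step 20
Reactants: 30 (1S,2S,4S,5E,9S,10S)-2-hydroxy-2,6,9-trimethyl-9-(4-methylpent-3-en-1-yl)bicyclo[8.1.0]undec-5-en-4-yl acetate
Product: 31 (1S,2S,4S,5E,9R,10S)-9-[(3S)-3-hydroperoxy-4-methylpent-4-en-1-yl]-2-hydroxy-2,6,9-trimethylbicyclo[8.1.0]undec-5-en-4-yl acetate
Conditions: O2, visible light, 5,10,15,20-tetraphenylporphyrin (1 mol %), CH2Cl2, 0 °C; preparative HPLC
Reagents that add atoms: dioxygen O=O
Why: Schenck ene reaction: singlet oxygen attacks the electron-rich side-chain alkene (the ring alkene is deactivated by its allylic acetate) with abstraction of a methyl hydrogen to give the secondary allylic hydroperoxide, and the (3′S) isomer is separated from its C3′ epimer and the tertiary hydroperoxide regioisomer.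

## Compound list

1 | ethyl (2S)-2-[(tert-butyldimethylsilyl)oxy]propanoate | CCOC(=O)[C@H](C)O[Si](C)(C)C(C)(C)C | starting material
2 | (2S)-2-[(tert-butyldimethylsilyl)oxy]propanal | O=C[C@H](C)O[Si](C)(C)C(C)(C)C | intermediate
3 | 6-methylhept-5-en-2-one | CC(=O)CCC=C(C)C | starting material
4 | diethyl 6-methylhepta-1,5-dien-2-yl phosphate | C=C(CCC=C(C)C)OP(=O)(OCC)OCC | intermediate (not isolated)
5 | 6-methylhept-5-en-1-yne | C#CCCC=C(C)C | intermediate
6 | [(1E)-2,6-dimethylhepta-1,5-dien-1-yl]dimethylaluminium | C[Al](C)/C=C(\C)CCC=C(C)C | intermediate (not isolated)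
7 | (1E)-1-iodo-2,6-dimethylhepta-1,5-diene | I/C=C(\C)CCC=C(C)C | intermediate
8 | [(1E)-2,6-dimethylhepta-1,5-dien-1-yl]lithium | [Li]/C=C(\C)CCC=C(C)C | intermediate (not isolated)
9 | (2S,3R,4E)-2-[(tert-butyldimethylsilyl)oxy]-5,9-dimethyldeca-4,8-dien-3-ol | C[C@H](O[Si](C)(C)C(C)(C)C)[C@H](O)/C=C(\C)CCC=C(C)C | intermediate
10 | (2S,3R,4E)-2-[(tert-butyldimethylsilyl)oxy]-5,9-dimethyldeca-4,8-dien-3-yl 2-(diphenylphosphanyl)benzoate | C[C@H](O[Si](C)(C)C(C)(C)C)[C@H](OC(=O)c1ccccc1P(c1ccccc1)c1ccccc1)/C=C(\C)CCC=C(C)C | intermediate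
11 | (4-bromobut-1-yn-1-yl)trimethylsilane | C[Si](C)(C)C#CCCBr | starting material
12 | [4-(trimethylsilyl)but-3-yn-1-yl]magnesium bromide | C[Si](C)(C)C#CCC[Mg]Br | intermediate (not isolated)
13 | tert-butyldimethyl{[(2S,3E,5S)-5-methyl-5-(4-methylpent-3-en-1-yl)-9-(trimethylsilyl)non-3-en-8-yn-2-yl]oxy}silane | C[C@H](O[Si](C)(C)C(C)(C)C)/C=C/[C@@](C)(CCC=C(C)C)CCC#C[Si](C)(C)C | intermediate
14 | (2S,3E,5S)-5-methyl-5-(4-methylpent-3-en-1-yl)non-3-en-8-yn-2-ol | C[C@H](O)/C=C/[C@@](C)(CCC=C(C)C)CCC#C | intermediate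
15 | {(1E,5S,6E,8S)-8-[(dimethylalumanyl)oxy]-2,5-dimethyl-5-(4-methylpent-3-en-1-yl)nona-1,6-dien-1-yl}dimethylaluminium | C[C@H](O[Al](C)C)/C=C/[C@@](C)(CCC=C(C)C)CC/C(C)=C/[Al](C)C | intermediate (not isolated)
16 | (2S,3E,5S,8E)-9-iodo-5,8-dimethyl-5-(4-methylpent-3-en-1-yl)nona-3,8-dien-2-ol | C[C@H](O)/C=C/[C@@](C)(CCC=C(C)C)CC/C(C)=C/I | intermediate
17 | (1S)-1-{(1S,2S)-2-[(1E,5S)-1-iodo-2,5,9-trimethyldeca-1,8-dien-5-yl]cyclopropyl}ethan-1-ol | C[C@H](O)[C@H]1C[C@@H]1[C@@](C)(CCC=C(C)C)CC/C(C)=C/I | intermediate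
18 | 1-{(1S,2S)-2-[(1E,5S)-1-iodo-2,5,9-trimethyldeca-1,8-dien-5-yl]cyclopropyl}ethan-1-one | CC(=O)[C@H]1C[C@@H]1[C@@](C)(CCC=C(C)C)CC/C(C)=C/I | intermediate
19 | triethyl phosphonoacetate | CCOC(=O)CP(=O)(OCC)OCC | starting material
20 | sodium salt of triethyl phosphonoacetate (phosphonate carbanion) | [Na+].CCOC(=O)[CH-]P(=O)(OCC)OCC | intermediate (not isolated)
21 | ethyl (2E)-3-{(1S,2S)-2-[(1E,5S)-1-iodo-2,5,9-trimethyldeca-1,8-dien-5-yl]cyclopropyl}but-2-enoate | CCOC(=O)/C=C(\C)[C@H]1C[C@@H]1[C@@](C)(CCC=C(C)C)CC/C(C)=C/I | intermediate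
22 | (2E)-3-{(1S,2S)-2-[(1E,5S)-1-iodo-2,5,9-trimethyldeca-1,8-dien-5-yl]cyclopropyl}but-2-en-1-ol | OC/C=C(\C)[C@H]1C[C@@H]1[C@@](C)(CCC=C(C)C)CC/C(C)=C/I | intermediate
23 | [(2R,3R)-3-{(1S,2S)-2-[(1E,5S)-1-iodo-2,5,9-trimethyldeca-1,8-dien-5-yl]cyclopropyl}-3-methyloxiran-2-yl]methanol | OC[C@H]1O[C@]1(C)[C@H]2C[C@@H]2[C@@](C)(CCC=C(C)C)CC/C(C)=C/I | intermediate
24 | (3S)-3-{(1S,2S)-2-[(1E,5S)-1-iodo-2,5,9-trimethyldeca-1,8-dien-5-yl]cyclopropyl}butane-1,3-diol | OCC[C@](C)(O)[C@H]1C[C@@H]1[C@@](C)(CCC=C(C)C)CC/C(C)=C/I | intermediate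
25 | (3S)-3-hydroxy-3-{(1S,2S)-2-[(1E,5S)-1-iodo-2,5,9-trimethyldeca-1,8-dien-5-yl]cyclopropyl}butanal | O=CC[C@](C)(O)[C@H]1C[C@@H]1[C@@](C)(CCC=C(C)C)CC/C(C)=C/I | intermediate
26 | alkenylchromium dichloride formed from 25 (CrCl2 in place of I) | O=CC[C@](C)(O)[C@H]1C[C@@H]1[C@@](C)(CCC=C(C)C)CC/C(C)=C/[Cr](Cl)Cl | intermediate (not isolated)
27 | (1S,2S,4RS,5E,9S,10S)-2,6,9-trimethyl-9-(4-methylpent-3-en-1-yl)bicyclo[8.1.0]undec-5-ene-2,4-diol | CC(C)=CCC[C@@]1(C)CC/C(C)=C/C(O)C[C@](C)(O)[C@H]2C[C@@H]21 | intermediate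
28 | (1S,2S,5E,9S,10S)-2-hydroxy-2,6,9-trimethyl-9-(4-methylpent-3-en-1-yl)bicyclo[8.1.0]undec-5-en-4-one | CC(C)=CCC[C@@]1(C)CC/C(C)=C/C(=O)C[C@](C)(O)[C@H]2C[C@@H]21 | intermediate
29 | (1S,2S,4S,5E,9S,10S)-2,6,9-trimethyl-9-(4-methylpent-3-en-1-yl)bicyclo[8.1.0]undec-5-ene-2,4-diol | CC(C)=CCC[C@@]1(C)CC/C(C)=C/[C@@H](O)C[C@](C)(O)[C@H]2C[C@@H]21 | intermediate
30 | (1S,2S,4S,5E,9S,10S)-2-hydroxy-2,6,9-trimethyl-9-(4-methylpent-3-en-1-yl)bicyclo[8.1.0]undec-5-en-4-yl acetate | CC(C)=CCC[C@@]1(C)CC/C(C)=C/[C@@H](OC(C)=O)C[C@](C)(O)[C@H]2C[C@@H]21 | intermediate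
31 | (1S,2S,4S,5E,9R,10S)-9-[(3S)-3-hydroperoxy-4-methylpent-4-en-1-yl]-2-hydroxy-2,6,9-trimethylbicyclo[8.1.0]undec-5-en-4-yl acetate | C=C(C)[C@H](CC[C@@]1(C)CC/C(C)=C/[C@@H](OC(C)=O)C[C@](C)(O)[C@H]2C[C@@H]21)OO | target

## Step count and risks

Total step count: 20. Longest linear sequence: 19 steps (3 to 31, steps 2 to 20).

The three steps most likely to fail:

Step 9 (directed cyclopropanation). Only moderate facial selectivity is expected for a methyl carbinol on an E alkene, the alkene sits next to a quaternary carbon, and the prenyl alkene can compete. The fallback sets out from 16. Oxidation with Dess–Martin periodinane gives the enone (3E,5S,8E)-9-iodo-5,8-dimethyl-5-(4-methylpent-3-en-1-yl)nona-3,8-dien-2-one F1. The three-membered ring is then built by a catalyst-controlled Corey–Chaykovsky reaction (Me3S(O)I, NaH, chiral LaLi3(2,2′-biphenyldiolate)3 with NaI, THF/toluene, rt, ligand enantiomer chosen for the (1S,2S) product). Conjugate addition and ring closure give the trans cyclopropyl ketone directly, and the route is rejoined at 18.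

Step 16 (ten-membered ring closure). The β-hydroxy aldehyde can undergo retro-aldol cleavage or dehydration during the slow, dilute reaction. The fallback sets out from 23 and closes the ring before the epoxide is opened. Dess–Martin oxidation gives the epoxy aldehyde (2S,3R)-3-{(1S,2S)-2-[(1E,5S)-1-iodo-2,5,9-trimethyldeca-1,8-dien-5-yl]cyclopropyl}-3-methyloxirane-2-carbaldehyde F2. CrCl2/NiCl2 closure on this robust aldehyde gives the macrocyclic epoxy alcohol (1S,2R,3R,5E,9S,10S)-2,3-epoxy-2,6,9-trimethyl-9-(4-methylpent-3-en-1-yl)bicyclo[8.1.0]undec-5-en-4-ol F3 (C4 epimers). Dess–Martin oxidation gives the epoxy enone (1S,2R,3S,5E,9S,10S)-2,3-epoxy-2,6,9-trimethyl-9-(4-methylpent-3-en-1-yl)bicyclo[8.1.0]undec-5-en-4-one F4. SmI2 (THF/MeOH, −78 °C) then cleaves the C–O bond α to the ketone and unveils the C2 carbinol, which rejoins the route at 28.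

Step 20 (photooxygenation). The ene reaction gives both C3′ epimers and the tertiary hydroperoxide regioisomer, so the wanted isomer is at best about a quarter of the mixture. The fallback sets out from 30 and sets C3′ by catalyst control. Epoxidation of the side-chain alkene with the D-fructose-derived Shi ketone (1,2:4,5-di-O-isopropylidene-β-D-erythro-2,3-hexodiulo-2,6-pyranose) and KHSO5 (K2CO3, MeCN/dimethoxymethane/H2O, 0 °C) gives the epoxide (1S,2S,4S,5E,9R,10S)-9-{2-[(2R)-3,3-dimethyloxiran-2-yl]ethyl}-2-hydroxy-2,6,9-trimethylbicyclo[8.1.0]undec-5-en-4-yl acetate F5. Isomerisation with Cp2TiCl (from Cp2TiCl2 and Mn, THF, rt) gives the allylic alcohol (1S,2S,4S,5E,9R,10S)-2-hydroxy-9-[(3R)-3-hydroxy-4-methylpent-4-en-1-yl]-2,6,9-trimethylbicyclo[8.1.0]undec-5-en-4-yl acetate F6 with retention at C3′. MsCl/Et3N (CH2Cl2, −40 °C) gives the mesylate (1S,2S,4S,5E,9R,10S)-2-hydroxy-2,6,9-trimethyl-9-{(3R)-4-methyl-3-[(methylsulfonyl)oxy]pent-4-en-1-yl}bicyclo[8.1.0]undec-5-en-4-yl acetate F7. Displacement with anhydrous H2O2 in Et2O (−78 to 0 °C) with inversion arrives at 31.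

## Further compounds

F1 | step 9 | (3E,5S,8E)-9-iodo-5,8-dimethyl-5-(4-methylpent-3-en-1-yl)nona-3,8-dien-2-one | CC(=O)/C=C/[C@@](C)(CCC=C(C)C)CC/C(C)=C/I
F2 | step 16 | (2S,3R)-3-{(1S,2S)-2-[(1E,5S)-1-iodo-2,5,9-trimethyldeca-1,8-dien-5-yl]cyclopropyl}-3-methyloxirane-2-carbaldehyde | O=C[C@H]1O[C@]1(C)[C@H]2C[C@@H]2[C@@](C)(CCC=C(C)C)CC/C(C)=C/I
F3 | step 16 | (1S,2R,3R,5E,9S,10S)-2,3-epoxy-2,6,9-trimethyl-9-(4-methylpent-3-en-1-yl)bicyclo[8.1.0]undec-5-en-4-ol | CC(C)=CCC[C@@]1(C)CC/C(C)=C/C(O)[C@H]3O[C@]3(C)[C@H]2C[C@@H]21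
F4 | step 16 | (1S,2R,3S,5E,9S,10S)-2,3-epoxy-2,6,9-trimethyl-9-(4-methylpent-3-en-1-yl)bicyclo[8.1.0]undec-5-en-4-one | CC(C)=CCC[C@@]1(C)CC/C(C)=C/C(=O)[C@H]3O[C@]3(C)[C@H]2C[C@@H]21
F5 | step 20 | (1S,2S,4S,5E,9R,10S)-9-{2-[(2R)-3,3-dimethyloxiran-2-yl]ethyl}-2-hydroxy-2,6,9-trimethylbicyclo[8.1.0]undec-5-en-4-yl acetate | CC1(C)O[C@@H]1CC[C@@]2(C)CC/C(C)=C/[C@@H](OC(C)=O)C[C@](C)(O)[C@H]3C[C@@H]32
F6 | step 20 | (1S,2S,4S,5E,9R,10S)-2-hydroxy-9-[(3R)-3-hydroxy-4-methylpent-4-en-1-yl]-2,6,9-trimethylbicyclo[8.1.0]undec-5-en-4-yl acetate | C=C(C)[C@@H](CC[C@@]1(C)CC/C(C)=C/[C@@H](OC(C)=O)C[C@](C)(O)[C@H]2C[C@@H]21)O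
F7 | step 20 | (1S,2S,4S,5E,9R,10S)-2-hydroxy-2,6,9-trimethyl-9-{(3R)-4-methyl-3-[(methylsulfonyl)oxy]pent-4-en-1-yl}bicyclo[8.1.0]undec-5-en-4-yl acetate | C=C(C)[C@@H](CC[C@@]1(C)CC/C(C)=C/[C@@H](OC(C)=O)C[C@](C)(O)[C@H]2C[C@@H]21)OS(C)(=O)=O
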